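**Retrosynthetic overview**
1. The C8 hydroxy aldehyde comes from a C8 ketone (equatorial addition of a one-carbon nucleophile, then oxidation of C17). The C12–C13 bond comes from a B-alkyl Suzuki–Miyaura coupling on a C9 vinyl group. Both lead back to the bicyclic β-methoxy enoate 10.
2. Compound 10 comes from the monocyclic carbinol 8 in one operation: ionisation at C5, shift of the C4–C10 bond to C5 (five-membered ring becomes ring A), and capture of the resulting C10 cation by C9 (ring B).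
3. Enabling feature: in ring A the array C10(CH3)–C4(CH3)2–C3(O), with C5 between C10 and C4, is a 3-oxy-1,2,2-trimethylcyclopentane carrying C5 as an exocyclic carbinol on C10. A cation at C5 pulls the tertiary C4 across and leaves the charge on C10, the very carbon that C9 must attack.
4. Carbinol 8 comes from the camphanic-acid-derived lactone 3 (MeLi opening), the bromo enoate 6 (enolate alkylation) and a Corey–Bakshi–Shibata reduction that sets C5.
5. Ring order: cyclopentane (chiral pool), then ring A by ring expansion and ring B by cyclisation, both in step 6.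

Key step: step 6

Remark on the chemistry: the target is read as an ent-labdane, (3R,5S,8R,9S,10R,13Z), i.e. trans-decalin, C3–OH equatorial, C8–OH axial and syn to the C10 methyl, formyl carbon C17 equatorial; labdane numbering is used for atoms (C1–C10 ring carbons, C11–C16 side chain, C18/C19 on C4, C20 on C10), and (1R,4S)-camphanic chloride is taken as a purchasable resolving agent.

**Route**

Step 1
Reactants: 1 (1R,4S)-4,7,7-trimethyl-3-oxo-2-oxabicyclo[2.2.1]heptane-1-carbonyl chloride [(+)-camphanic chloride]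
Product: 3 (1R,4S)-4,7,7-trimethyl-2-oxabicyclo[2.2.1]heptan-3-one, via Barton ester 2 (not isolated)
Conditions: sodium 2-thioxopyridin-1(2H)-olate, DMAP (cat.), PhMe, rt, dark; then t-BuSH, hν (tungsten lamp), 80 °C
Reagents that add atoms: none
Why: Barton reductive decarboxylation, in which the thiohydroxamate ester should fragment to CO2 and the bridgehead α-oxy radical that takes H from the thiol, the carbinol centre (future C3, R) being held by the bicycle.

Step 2
Reactants: 3 (1R,4S)-4,7,7-trimethyl-2-oxabicyclo[2.2.1]heptan-3-one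
Product: 4 1-[(1S,3R)-3-hydroxy-1,2,2-trimethylcyclopentyl]ethan-1-one
Conditions: MeLi (1.05 equiv), THF, −78 °C; then H2O
Reagents that add atoms: methyllithium, [Li]C
Why: Single addition of an organolithium to a strained, hindered γ-lactone (lactone to methyl ketone), the lithium hemiketalate being expected to persist at −78 °C and to open only on work-up.

Step 3
Reactants: 4 1-[(1S,3R)-3-hydroxy-1,2,2-trimethylcyclopentyl]ethan-1-one
Product: 5 1-[(1S,3R)-3-(tert-butyldimethylsilyloxy)-1,2,2-trimethylcyclopentyl]ethan-1-one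
Conditions: TBSCl, imidazole, DMAP (cat.), DMF, 50 °C
Reagents that add atoms: tert-butyl(chloro)dimethylsilane, CC(C)(C)[Si](C)(C)Cl
Why: Silyl ether formation on the secondary alcohol under conditions that do not enolise the ketone.

Step 4
Reactants: 5 1-[(1S,3R)-3-(tert-butyldimethylsilyloxy)-1,2,2-trimethylcyclopentyl]ethan-1-one; 6 methyl (E)-4-bromo-3-methoxybut-2-enoate
Product: 7 methyl (2E)-6-[(1S,3R)-3-(tert-butyldimethylsilyloxy)-1,2,2-trimethylcyclopentyl]-3-methoxy-6-oxohex-2-enoate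
Conditions: lithium diisopropylamide, THF, −78 °C; then 6, DMPU, −78 → −30 °C
Reagents that add atoms: methyl (E)-4-bromo-3-methoxybut-2-enoate (reactant 6), COC(=O)/C=C(/OC)CBr
Why: Enolate alkylation, in which the only possible enolate (C10 is quaternary) should displace the allylic bromide by SN2 and so install C6–C11 with C8 already at the enol ether level.

Step 5
Reactants: 7 methyl (2E)-6-[(1S,3R)-3-(tert-butyldimethylsilyloxy)-1,2,2-trimethylcyclopentyl]-3-methoxy-6-oxohex-2-enoate
Product: 8 methyl (2E,6R)-6-[(1S,3R)-3-(tert-butyldimethylsilyloxy)-1,2,2-trimethylcyclopentyl]-6-hydroxy-3-methoxyhex-2-enoate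
Conditions: (S)-2-methyl-CBS-oxazaborolidine (20 mol%), BH3·SMe2, THF, −20 °C; then MeOH, H2O
Reagents that add atoms: none
Why: Corey–Bakshi–Shibata reduction, in which the (S)-catalyst treats the tertiary cyclopentyl group as the large and the CH2 chain as the small substituent and should give the (R)-carbinol at C5 under catalyst control.

Step 6
Reactants: 8 methyl (2E,6R)-6-[(1S,3R)-3-(tert-butyldimethylsilyloxy)-1,2,2-trimethylcyclopentyl]-6-hydroxy-3-methoxyhex-2-enoate
Product: 10 methyl (4aS,6R,8aR)-6-(tert-butyldimethylsilyloxy)-2-methoxy-5,5,8a-trimethyl-3,4,4a,5,6,7,8,8a-octahydronaphthalene-1-carboxylate, via triflate 9 (not isolated)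
Conditions: Tf2O (1.2 equiv), 2,6-di-tert-butyl-4-methylpyridine (3 equiv), CH2Cl2, −78 → 0 °C
Reagents that add atoms: none
Why: Proposed new method: the C5 triflate 9, a neopentyl-type secondary sulfonate, should ionise with anti-periplanar migration of the C4–C10 bond (tertiary C4 is the best migrating group and the shift relieves cyclopentane strain), which moves C4 to C5 and turns the cyclopentane C10–C1–C2–C3–C4 into the six-membered ring A C10–C1–C2–C3–C4–C5 with a tertiary cation at C10; C9 of the β-methoxyacrylate then attacks C10 and the C8 oxocarbenium ion loses H9 to the pyridine base, regenerating the push–pull enol ether. The closest known reaction types are the solvolytic Wagner–Meerwein ring expansion of 1-(1-methylcyclopentyl)alkyl sulfonates to 1-methylcyclohexyl cations and the cation–olefin cyclisation of 2-substituted 1-methylcyclohexyl cations onto β-keto ester or enol ether terminators; their union in one flask on this substrate class is the new element. Ring A arises by the 1,2-alkyl shift (ring expansion, not a cyclisation) and ring B by 6-endo-trig attack of the C8=C9 π bond on C10 through a chair transition state. C5 is set by inversion, C4 entering anti to the departing oxygen so that the (R)-carbinol of step 5 becomes (S)-C5, whereas C10 is planar in the ring-expanded cation (its configuration in the cyclopentane is erased) and is attacked on the face anti to the axial C4 methyl with the C5 chain and the C3 silyl ether equatorial, which should give the trans-decalin with (R)-C10; C3 is untouched. The step needs C4 to migrate in preference to C1 or the methyl group (secured by the tertiary migrating carbon and by the rotamer that keeps the sulfonate away from the gem-dimethyl group) and ring closure to outrun elimination or direct displacement at C5 (secured by the non-nucleophilic medium, the hindered base, the neopentyl shielding of C5 and the 5-endo geometry that C9 would need to reach C5). Attack of the methoxy oxygen on C10 would only give an oxonium ion that can revert, so C-alkylation is the productive exit.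

Step 7
Reactants: 10 methyl (4aS,6R,8aR)-6-(tert-butyldimethylsilyloxy)-2-methoxy-5,5,8a-trimethyl-3,4,4a,5,6,7,8,8a-octahydronaphthalene-1-carboxylate
Product: 11 [(4aS,6R,8aR)-6-(tert-butyldimethylsilyloxy)-2-methoxy-5,5,8a-trimethyl-3,4,4a,5,6,7,8,8a-octahydronaphthalen-1-yl]methanol
Conditions: diisobutylaluminium hydride (2.5 equiv), CH2Cl2, −78 → 0 °C; aq. potassium sodium tartrate
Reagents that add atoms: none
Why: Hydride 1,2-reduction of the vinylogous carbonate ester to the allylic alcohol, which leaves the tetrasubstituted enol ether untouched.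

Step 8
Reactants: 11 [(4aS,6R,8aR)-6-(tert-butyldimethylsilyloxy)-2-methoxy-5,5,8a-trimethyl-3,4,4a,5,6,7,8,8a-octahydronaphthalen-1-yl]methanol
Product: 12 (4aS,6R,8aR)-6-(tert-butyldimethylsilyloxy)-2-methoxy-5,5,8a-trimethyl-3,4,4a,5,6,7,8,8a-octahydronaphthalene-1-carbaldehyde
Conditions: MnO2 (activated, excess), CH2Cl2, rt
Reagents that add atoms: none
Why: Allylic alcohol oxidation with MnO2 under neutral conditions, chosen to spare the acid-sensitive 3-methoxy allylic alcohol and its enol ether.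

Step 9
Reactants: 12 (4aS,6R,8aR)-6-(tert-butyldimethylsilyloxy)-2-methoxy-5,5,8a-trimethyl-3,4,4a,5,6,7,8,8a-octahydronaphthalene-1-carbaldehyde
Product: 13 tert-butyl{[(2R,4aR,8aS)-5-ethenyl-6-methoxy-1,1,4a-trimethyl-1,2,3,4,4a,7,8,8a-octahydronaphthalen-2-yl]oxy}dimethylsilane
Conditions: Ph3PCH3Br, KOtBu, THF, 0 °C → rt
Reagents that add atoms: methyltriphenylphosphonium bromide, C[P+](c1ccccc1)(c1ccccc1)c1ccccc1.[Br-]
Why: Wittig methylenation of the aldehyde to give the 2-methoxy-1,3-diene that carries C11=C12.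

Step 10
Reactants: 14 methyl but-2-ynoate
Product: 15 methyl (Z)-3-iodobut-2-enoate
Conditions: NaI, AcOH, 110 °C
Reagents that add atoms: sodium iodide, [Na+].[I-]
Why: Hydroiodination of an ynoate by conjugate addition of iodide and anti protonation, the known Z-selective route to β-iodo enoates.

Step 11
Reactants: 13 tert-butyl{[(2R,4aR,8aS)-5-ethenyl-6-methoxy-1,1,4a-trimethyl-1,2,3,4,4a,7,8,8a-octahydronaphthalen-2-yl]oxy}dimethylsilane; 15 methyl (Z)-3-iodobut-2-enoate
Product: 17 methyl (2Z)-5-[(4aS,6R,8aR)-6-(tert-butyldimethylsilyloxy)-2-methoxy-5,5,8a-trimethyl-3,4,4a,5,6,7,8,8a-octahydronaphthalen-1-yl]-3-methylpent-2-enoate, via alkylborane 16 (not isolated)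
Conditions: 9-BBN-H, THF, 0 °C → rt; then 15, Pd(dppf)Cl2 (5 mol%), AsPh3, Cs2CO3, DMF/H2O, rt
Reagents that add atoms: methyl (Z)-3-iodobut-2-enoate (reactant 15), COC(=O)/C=C(/C)I
Why: Anti-Markovnikov hydroboration of the terminal vinyl carbon (the tetrasubstituted enol ether is inert to 9-BBN-H) followed by B-alkyl Suzuki–Miyaura coupling, which joins C12 to C13 with retention of the Z geometry of the iodide.

Step 12
Reactants: 17 methyl (2Z)-5-[(4aS,6R,8aR)-6-(tert-butyldimethylsilyloxy)-2-methoxy-5,5,8a-trimethyl-3,4,4a,5,6,7,8,8a-octahydronaphthalen-1-yl]-3-methylpent-2-enoate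
Product: 18 methyl (2Z)-5-[(1S,4aS,6R,8aR)-6-hydroxy-5,5,8a-trimethyl-2-oxodecahydronaphthalen-1-yl]-3-methylpent-2-enoate
Conditions: 2 M aq. HCl, THF/MeOH, 40 °C
Reagents that add atoms: water, O
Why: Acid hydrolysis of the enol ether to the C8 ketone with concurrent cleavage of the silyl ether, C9 being protonated and then equilibrated through the enol to the equatorial side chain (thermodynamic control, S).

Step 13
Reactants: 18 methyl (2Z)-5-[(1S,4aS,6R,8aR)-6-hydroxy-5,5,8a-trimethyl-2-oxodecahydronaphthalen-1-yl]-3-methylpent-2-enoate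
Product: 20 methyl (2Z)-5-[(1S,2R,4aS,6R,8aR)-2,6-dihydroxy-2-(hydroxymethyl)-5,5,8a-trimethyldecahydronaphthalen-1-yl]-3-methylpent-2-enoate, via silylmethyl carbinol 19 (not isolated)
Conditions: i-PrO(Me)2SiCH2MgCl (3 equiv, from the chloride and Mg), THF, −20 → 0 °C; then KF, KHCO3, 30% H2O2, THF/MeOH, rt
Reagents that add atoms: {[dimethyl(propan-2-yloxy)silyl]methyl}magnesium chloride, CC(C)O[Si](C)(C)C[Mg]Cl; hydrogen peroxide, OO
Why: Grignard 1,2-addition from the equatorial direction (the axial path is blocked by the 1,3-diaxial C10 methyl), which should place C17 equatorial and the C8 hydroxyl axial (R), followed by Tamao oxidation of the C–Si bond to the primary alcohol.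

Step 14
Reactants: 20 methyl (2Z)-5-[(1S,2R,4aS,6R,8aR)-2,6-dihydroxy-2-(hydroxymethyl)-5,5,8a-trimethyldecahydronaphthalen-1-yl]-3-methylpent-2-enoate
Product: 21 (2Z)-5-[(1S,2R,4aS,6R,8aR)-2,6-dihydroxy-2-(hydroxymethyl)-5,5,8a-trimethyldecahydronaphthalen-1-yl]-3-methylpent-2-enoic acid
Conditions: LiOH, THF/H2O, rt; then 1 M HCl to pH 3
Reagents that add atoms: lithium hydroxide, [Li+].[OH-]
Why: Ester saponification carried out before the aldehyde exists, so that the base-sensitive α-hydroxy aldehyde never meets hydroxide.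

Step 15
Reactants: 21 (2Z)-5-[(1S,2R,4aS,6R,8aR)-2,6-dihydroxy-2-(hydroxymethyl)-5,5,8a-trimethyldecahydronaphthalen-1-yl]-3-methylpent-2-enoic acid
Product: 22 (2Z)-5-[(1S,2R,4aS,6R,8aR)-2-formyl-2,6-dihydroxy-5,5,8a-trimethyldecahydronaphthalen-1-yl]-3-methylpent-2-enoic acid (target)
Conditions: TEMPO (cat.), N-chlorosuccinimide, Bu4NCl (cat.), CH2Cl2/aq. NaHCO3 buffer, 0 °C
Reagents that add atoms: none
Why: Oxoammonium (TEMPO) oxidation, which should select the primary C17 alcohol over the hindered secondary C3 and the tertiary C8 hydroxyls and stop at the aldehyde without glycol cleavage.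

**Compound list**
1 | (1R,4S)-4,7,7-trimethyl-3-oxo-2-oxabicyclo[2.2.1]heptane-1-carbonyl chloride | C[C@@]12CC[C@@](C(=O)Cl)(OC1=O)C2(C)C | starting material
2 | 2-thioxopyridin-1(2H)-yl (1R,4S)-4,7,7-trimethyl-3-oxo-2-oxabicyclo[2.2.1]heptane-1-carboxylate (Barton ester) | C[C@@]12CC[C@@](C(=O)ON3C=CC=CC3=S)(OC1=O)C2(C)C | intermediate
3 | (1R,4S)-4,7,7-trimethyl-2-oxabicyclo[2.2.1]heptan-3-one | C[C@@]12CC[C@@H](OC1=O)C2(C)C | intermediate
4 | 1-[(1S,3R)-3-hydroxy-1,2,2-trimethylcyclopentyl]ethan-1-one | C[C@]1(C(C)=O)CC[C@@H](O)C1(C)C | intermediate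
5 | 1-[(1S,3R)-3-(tert-butyldimethylsilyloxy)-1,2,2-trimethylcyclopentyl]ethan-1-one | C[C@]1(C(C)=O)CC[C@@H](O[Si](C)(C)C(C)(C)C)C1(C)C | intermediate
6 | methyl (E)-4-bromo-3-methoxybut-2-enoate | COC(=O)/C=C(/OC)CBr | starting material
7 | methyl (2E)-6-[(1S,3R)-3-(tert-butyldimethylsilyloxy)-1,2,2-trimethylcyclopentyl]-3-methoxy-6-oxohex-2-enoate | COC(=O)/C=C(/OC)CCC(=O)[C@@]1(C)CC[C@@H](O[Si](C)(C)C(C)(C)C)C1(C)C | intermediate
8 | methyl (2E,6R)-6-[(1S,3R)-3-(tert-butyldimethylsilyloxy)-1,2,2-trimethylcyclopentyl]-6-hydroxy-3-methoxyhex-2-enoate | COC(=O)/C=C(/OC)CC[C@@H](O)[C@@]1(C)CC[C@@H](O[Si](C)(C)C(C)(C)C)C1(C)C | intermediate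
9 | methyl (2E,6R)-6-[(1S,3R)-3-(tert-butyldimethylsilyloxy)-1,2,2-trimethylcyclopentyl]-3-methoxy-6-(trifluoromethanesulfonyloxy)hex-2-enoate | COC(=O)/C=C(/OC)CC[C@@H](OS(=O)(=O)C(F)(F)F)[C@@]1(C)CC[C@@H](O[Si](C)(C)C(C)(C)C)C1(C)C | intermediate
10 | methyl (4aS,6R,8aR)-6-(tert-butyldimethylsilyloxy)-2-methoxy-5,5,8a-trimethyl-3,4,4a,5,6,7,8,8a-octahydronaphthalene-1-carboxylate | COC(=O)C1=C(OC)CC[C@H]2[C@@]1(C)CC[C@@H](O[Si](C)(C)C(C)(C)C)C2(C)C | intermediate
11 | [(4aS,6R,8aR)-6-(tert-butyldimethylsilyloxy)-2-methoxy-5,5,8a-trimethyl-3,4,4a,5,6,7,8,8a-octahydronaphthalen-1-yl]methanol | OCC1=C(OC)CC[C@H]2[C@@]1(C)CC[C@@H](O[Si](C)(C)C(C)(C)C)C2(C)C | intermediate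
12 | (4aS,6R,8aR)-6-(tert-butyldimethylsilyloxy)-2-methoxy-5,5,8a-trimethyl-3,4,4a,5,6,7,8,8a-octahydronaphthalene-1-carbaldehyde | O=CC1=C(OC)CC[C@H]2[C@@]1(C)CC[C@@H](O[Si](C)(C)C(C)(C)C)C2(C)C | intermediate
13 | tert-butyl{[(2R,4aR,8aS)-5-ethenyl-6-methoxy-1,1,4a-trimethyl-1,2,3,4,4a,7,8,8a-octahydronaphthalen-2-yl]oxy}dimethylsilane | C=CC1=C(OC)CC[C@H]2[C@@]1(C)CC[C@@H](O[Si](C)(C)C(C)(C)C)C2(C)C | intermediate
14 | methyl but-2-ynoate | CC#CC(=O)OC | starting material
15 | methyl (Z)-3-iodobut-2-enoate | COC(=O)/C=C(/C)I | intermediate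
16 | 9-{2-[(4aS,6R,8aR)-6-(tert-butyldimethylsilyloxy)-2-methoxy-5,5,8a-trimethyl-3,4,4a,5,6,7,8,8a-octahydronaphthalen-1-yl]ethyl}-9-borabicyclo[3.3.1]nonane | B3(C4CCCC3CCC4)CCC1=C(OC)CC[C@H]2[C@@]1(C)CC[C@@H](O[Si](C)(C)C(C)(C)C)C2(C)C | intermediate
17 | methyl (2Z)-5-[(4aS,6R,8aR)-6-(tert-butyldimethylsilyloxy)-2-methoxy-5,5,8a-trimethyl-3,4,4a,5,6,7,8,8a-octahydronaphthalen-1-yl]-3-methylpent-2-enoate | COC(=O)/C=C(/C)CCC1=C(OC)CC[C@H]2[C@@]1(C)CC[C@@H](O[Si](C)(C)C(C)(C)C)C2(C)C | intermediate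
18 | methyl (2Z)-5-[(1S,4aS,6R,8aR)-6-hydroxy-5,5,8a-trimethyl-2-oxodecahydronaphthalen-1-yl]-3-methylpent-2-enoate | C/C(=C/C(=O)OC)CC[C@H]1[C@]2(C)CC[C@@H](O)C(C)(C)[C@H]2CCC1=O | intermediate
19 | methyl (2Z)-5-[(1S,2R,4aS,6R,8aR)-2-{[dimethyl(propan-2-yloxy)silyl]methyl}-2,6-dihydroxy-5,5,8a-trimethyldecahydronaphthalen-1-yl]-3-methylpent-2-enoate | C/C(=C/C(=O)OC)CC[C@H]1[C@]2(C)CC[C@@H](O)C(C)(C)[C@H]2CC[C@]1(O)C[Si](C)(C)OC(C)C | intermediate
20 | methyl (2Z)-5-[(1S,2R,4aS,6R,8aR)-2,6-dihydroxy-2-(hydroxymethyl)-5,5,8a-trimethyldecahydronaphthalen-1-yl]-3-methylpent-2-enoate | C/C(=C/C(=O)OC)CC[C@H]1[C@]2(C)CC[C@@H](O)C(C)(C)[C@H]2CC[C@]1(O)CO | intermediate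
21 | (2Z)-5-[(1S,2R,4aS,6R,8aR)-2,6-dihydroxy-2-(hydroxymethyl)-5,5,8a-trimethyldecahydronaphthalen-1-yl]-3-methylpent-2-enoic acid | C/C(=C/C(=O)O)CC[C@H]1[C@]2(C)CC[C@@H](O)C(C)(C)[C@H]2CC[C@]1(O)CO | intermediate
22 | (2Z)-5-[(1S,2R,4aS,6R,8aR)-2-formyl-2,6-dihydroxy-5,5,8a-trimethyldecahydronaphthalen-1-yl]-3-methylpent-2-enoic acid | C/C(=C/C(=O)O)CC[C@H]1[C@]2(C)CC[C@@H](O)C(C)(C)[C@H]2CC[C@]1(O)C=O | target

**Step count and risks**
Total step count: 15. Longest linear sequence: 14 steps (steps 1–9 and 11–15; step 10 is a one-step side branch).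

Step 6 (the labelled step). The cascade may be diverted by elimination of the triflate towards C6, by migration of C1 or of the C10 methyl group in place of C4, or by proton loss from the C10 cation before ring B closes. The fallback uses known chemistry, sets out from 8 and comes back at 10. Carbinol 8 is converted into its methanesulfonate, methyl (2E,6R)-6-[(1S,3R)-3-(tert-butyldimethylsilyloxy)-1,2,2-trimethylcyclopentyl]-3-methoxy-6-(methanesulfonyloxy)hex-2-enoate F1 (MsCl, Et3N). Heating in NaOAc-buffered acetic acid, the classical Wagner–Meerwein ring expansion ending in proton loss, is expected to give the cyclohexene methyl (2E)-5-[(5R)-5-(tert-butyldimethylsilyloxy)-2,6,6-trimethylcyclohex-1-en-1-yl]-3-methoxypent-2-enoate F2; its double-bond isomers converge later on the same C10 cation. Dilute aqueous acid hydrolyses the enol ether to the β-keto ester methyl 5-[(5R)-5-(tert-butyldimethylsilyloxy)-2,6,6-trimethylcyclohex-1-en-1-yl]-3-oxopentanoate F3. SnCl4 in CH2Cl2 closes ring B by the established cyclisation of cyclohexenyl β-keto esters to methyl (1S,4aS,6R,8aR)-6-(tert-butyldimethylsilyloxy)-5,5,8a-trimethyl-2-oxodecahydronaphthalene-1-carboxylate F4, the equatorial C3 silyl ether now selecting the chair that sets C5 and C10. O-Methylation (Me2SO4, K2CO3, acetone) returns 10.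

Step 4. The enolate may act as a base towards the acidic bromide, or add to its β-carbon with loss of methoxide, in place of SN2 displacement. The fallback sets out from 3 and comes back at 7 by building the chain from the other end. Lactone 3 is opened with the Grignard reagent of 2-(2-bromoethyl)-1,3-dioxolane to 3-(1,3-dioxolan-2-yl)-1-[(1S,3R)-3-hydroxy-1,2,2-trimethylcyclopentyl]propan-1-one F5, which is silylated (TBSCl, imidazole) to 1-[(1S,3R)-3-(tert-butyldimethylsilyloxy)-1,2,2-trimethylcyclopentyl]-3-(1,3-dioxolan-2-yl)propan-1-one F6. Mild acetal hydrolysis (pyridinium p-toluenesulfonate, wet acetone) gives 4-[(1S,3R)-3-(tert-butyldimethylsilyloxy)-1,2,2-trimethylcyclopentyl]-4-oxobutanal F7. Roskamp homologation (methyl diazoacetate, SnCl2 cat.) gives methyl 6-[(1S,3R)-3-(tert-butyldimethylsilyloxy)-1,2,2-trimethylcyclopentyl]-3,6-dioxohexanoate F8, and O-methylation of the β-keto ester (Me2SO4, K2CO3, acetone) gives 7.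

Step 13. Enolisation of the hindered C8 ketone by the Grignard reagent, addition to the ester, or erosion of the equatorial preference may intervene. The fallback sets out from 18 and comes back at 22. Vinylmagnesium bromide pre-complexed with anhydrous CeCl3 (a less basic organocerium nucleophile) adds to 18 to give methyl (2Z)-5-[(1S,2S,4aS,6R,8aR)-2-ethenyl-2,6-dihydroxy-5,5,8a-trimethyldecahydronaphthalen-1-yl]-3-methylpent-2-enoate F9. LiOH gives (2Z)-5-[(1S,2S,4aS,6R,8aR)-2-ethenyl-2,6-dihydroxy-5,5,8a-trimethyldecahydronaphthalen-1-yl]-3-methylpent-2-enoic acid F10. OsO4 (cat.) with N-methylmorpholine N-oxide should dihydroxylate the vinyl group in preference to the electron-poor trisubstituted enoic acid, giving (2Z)-5-[(1S,2R,4aS,6R,8aR)-2-(1,2-dihydroxyethyl)-2,6-dihydroxy-5,5,8a-trimethyldecahydronaphthalen-1-yl]-3-methylpent-2-enoic acid F11 (both epimers at the new secondary carbinol). NaIO4 (one equivalent, 0 °C) cleaves the terminal glycol to 22.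

**Further compounds**
F1 | step 6 | methyl (2E,6R)-6-[(1S,3R)-3-(tert-butyldimethylsilyloxy)-1,2,2-trimethylcyclopentyl]-3-methoxy-6-(methanesulfonyloxy)hex-2-enoate | COC(=O)/C=C(/OC)CC[C@@H](OS(C)(=O)=O)[C@@]1(C)CC[C@@H](O[Si](C)(C)C(C)(C)C)C1(C)C
F2 | step 6 | methyl (2E)-5-[(5R)-5-(tert-butyldimethylsilyloxy)-2,6,6-trimethylcyclohex-1-en-1-yl]-3-methoxypent-2-enoate | COC(=O)/C=C(/OC)CCC1=C(C)CC[C@@H](O[Si](C)(C)C(C)(C)C)C1(C)C
F3 | step 6 | methyl 5-[(5R)-5-(tert-butyldimethylsilyloxy)-2,6,6-trimethylcyclohex-1-en-1-yl]-3-oxopentanoate | COC(=O)CC(=O)CCC1=C(C)CC[C@@H](O[Si](C)(C)C(C)(C)C)C1(C)C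
F4 | step 6 | methyl (1S,4aS,6R,8aR)-6-(tert-butyldimethylsilyloxy)-5,5,8a-trimethyl-2-oxodecahydronaphthalene-1-carboxylate | COC(=O)[C@@H]1C(=O)CC[C@H]2[C@@]1(C)CC[C@@H](O[Si](C)(C)C(C)(C)C)C2(C)C
F5 | step 4 | 3-(1,3-dioxolan-2-yl)-1-[(1S,3R)-3-hydroxy-1,2,2-trimethylcyclopentyl]propan-1-one | C[C@]1(C(=O)CCC2OCCO2)CC[C@@H](O)C1(C)C
F6 | step 4 | 1-[(1S,3R)-3-(tert-butyldimethylsilyloxy)-1,2,2-trimethylcyclopentyl]-3-(1,3-dioxolan-2-yl)propan-1-one | C[C@]1(C(=O)CCC2OCCO2)CC[C@@H](O[Si](C)(C)C(C)(C)C)C1(C)C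
F7 | step 4 | 4-[(1S,3R)-3-(tert-butyldimethylsilyloxy)-1,2,2-trimethylcyclopentyl]-4-oxobutanal | C[C@]1(C(=O)CCC=O)CC[C@@H](O[Si](C)(C)C(C)(C)C)C1(C)C
F8 | step 4 | methyl 6-[(1S,3R)-3-(tert-butyldimethylsilyloxy)-1,2,2-trimethylcyclopentyl]-3,6-dioxohexanoate | COC(=O)CC(=O)CCC(=O)[C@@]1(C)CC[C@@H](O[Si](C)(C)C(C)(C)C)C1(C)C
F9 | step 13 | methyl (2Z)-5-[(1S,2S,4aS,6R,8aR)-2-ethenyl-2,6-dihydroxy-5,5,8a-trimethyldecahydronaphthalen-1-yl]-3-methylpent-2-enoate | C/C(=C/C(=O)OC)CC[C@H]1[C@]2(C)CC[C@@H](O)C(C)(C)[C@H]2CC[C@]1(O)C=C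
F10 | step 13 | (2Z)-5-[(1S,2S,4aS,6R,8aR)-2-ethenyl-2,6-dihydroxy-5,5,8a-trimethyldecahydronaphthalen-1-yl]-3-methylpent-2-enoic acid | C/C(=C/C(=O)O)CC[C@H]1[C@]2(C)CC[C@@H](O)C(C)(C)[C@H]2CC[C@]1(O)C=C
F11 | step 13 | (2Z)-5-[(1S,2R,4aS,6R,8aR)-2-(1,2-dihydroxyethyl)-2,6-dihydroxy-5,5,8a-trimethyldecahydronaphthalen-1-yl]-3-methylpent-2-enoic acid, both epimers at the side-chain carbinol | C/C(=C/C(=O)O)CC[C@H]1[C@]2(C)CC[C@@H](O)C(C)(C)[C@H]2CC[C@]1(O)C(O)CO
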